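## Retrosynthetic overview

1. The last C–C bond made is the exocyclic C=C of the (Z)-γ-ylidenebutenolide: vinylogous aldol condensation of a 3-substituted furan-2(5H)-one (fragment 1) with a C22 tetraenynal (fragment 2), then desilylation.
2. Fragment 2 comes from chiral-pool (4R,6R)-actinol: enol triflate, Sonogashira coupling with (E)-3-methylpent-2-en-4-yn-1-ol, then Horner–Wadsworth–Emmons (C4) and Wittig (C3) chain extension.
3. The butenolide ring of fragment 1 is closed last, by palladium-catalysed carbonylative lactonisation of a (Z)-3-iodoallylic alcohol grown from an ethynyl group on C2.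
4. Key disconnection: O1–C7a of the hexahydrobenzofuran. O1 sits between C2 and the quaternary C7a with the C3=C3a double bond between them, so the dihydrofuran ring is one oxygen atom added 1,4 across a C2=C3–C3a=C7a diene. It opens retrosynthetically to the C2–C3 oxirane next to a C3a=C7a ring alkene (a vinyl oxirane), and a 1,3-shift of oxygen from C3 to C7a closes it, the inverse of the epoxide-to-furanoid rearrangement.
5. Ring order and stereochemical relay: bought cyclohexanedione ring (C6 masked as a ketal) → Sharpless oxirane (sets C2) → dihydrofuran (key step, C2 sets C7a) → C6 ketone reduced under control of the C4 and C7a methyls → butenolide. The cyclohexene ring of fragment 2 is taken from actinol.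

Key step: step 7

Assumption: rac-2,2,6-trimethylcyclohexane-1,4-dione and (4R,6R)-4-hydroxy-2,2,6-trimethylcyclohexan-1-one (actinol) are taken as purchasable; the bicyclic end group is numbered as a 1-benzofuran (O1, C2, C3, C3a, C4 to C7, C7a) throughout, and polyenes are handled in the dark under argon.

## Route

**Fragment 1 (steps 1–12)**

Step 1
Reactants: 1 rac-2,2,6-trimethylcyclohexane-1,4-dione
Product: 2 rac-7,7,9-trimethyl-1,4-dioxaspiro[4.5]decan-8-one
Conditions: HOCH2CH2OH (1.1 equiv), p-TsOH·H2O (cat.), benzene, Dean–Stark, reflux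
Reagents that add atoms: ethane-1,2-diol, OCCO
Why: acid-catalysed ketalisation should be selective for the unhindered C4 carbonyl because the other carbonyl is flanked by a quaternary and a methyl-bearing carbon; the single stereocentre is erased in step 2.

Step 2
Reactants: 2 rac-7,7,9-trimethyl-1,4-dioxaspiro[4.5]decan-8-one
Product: 4 7,9,9-trimethyl-1,4-dioxaspiro[4.5]dec-7-en-8-yl trifluoromethanesulfonate, via lithium enolate 3 (not isolated)
Conditions: LiN(i-Pr)2, THF, −78 → 0 °C; PhNTf2, −78 °C → rt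
Reagents that add atoms: N-phenylbis(trifluoromethanesulfonimide), O=S(=O)(N(c1ccccc1)S(=O)(=O)C(F)(F)F)C(F)(F)F
Why: enol triflate formation; the ketone has a single α-hydrogen, so only one (tetrasubstituted) enolate can form and it is O-sulfonylated.

Step 3
Reactants: 4 7,9,9-trimethyl-1,4-dioxaspiro[4.5]dec-7-en-8-yl trifluoromethanesulfonate; 5 (E)-3-(tributylstannyl)prop-2-en-1-ol
Product: 6 (E)-3-(7,9,9-trimethyl-1,4-dioxaspiro[4.5]dec-7-en-8-yl)prop-2-en-1-ol
Conditions: Pd2(dba)3 (2.5 mol %), AsPh3 (20 mol %), LiCl (3 equiv), NMP, 50 °C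
Reagents that add atoms: none
Why: Stille coupling of the hindered vinyl triflate; the (E)-geometry of the stannane is retained.

Step 4
Reactants: 6 (E)-3-(7,9,9-trimethyl-1,4-dioxaspiro[4.5]dec-7-en-8-yl)prop-2-en-1-ol
Product: 7 [(2S,3S)-3-(7,9,9-trimethyl-1,4-dioxaspiro[4.5]dec-7-en-8-yl)oxiran-2-yl]methanol
Conditions: Ti(OiPr)4 (10 mol %), L-(+)-diethyl tartrate (12 mol %), t-BuOOH (2 equiv), 4 Å molecular sieves, CH2Cl2, −25 °C
Reagents that add atoms: tert-butyl hydroperoxide, CC(C)(C)OO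
Why: Katsuki–Sharpless asymmetric epoxidation touches only the allylic-alcohol double bond (the tetrasubstituted ring alkene is not directed), and the L-(+)-tartrate ligand should give the (2S,3S)-oxirane, which fixes the future C2 stereocentre.

Step 5
Reactants: 7 [(2S,3S)-3-(7,9,9-trimethyl-1,4-dioxaspiro[4.5]dec-7-en-8-yl)oxiran-2-yl]methanol
Product: 8 (2R,3S)-3-(7,9,9-trimethyl-1,4-dioxaspiro[4.5]dec-7-en-8-yl)oxirane-2-carbaldehyde
Conditions: Dess–Martin periodinane, pyridine, CH2Cl2, 0 °C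
Reagents that add atoms: none
Why: pyridine-buffered Dess–Martin oxidation of the primary alcohol; neither oxirane carbon is touched (the descriptor changes by priority only).

Step 6
Reactants: 8 (2R,3S)-3-(7,9,9-trimethyl-1,4-dioxaspiro[4.5]dec-7-en-8-yl)oxirane-2-carbaldehyde
Product: 9 8-[(2S,3S)-3-ethynyloxiran-2-yl]-7,9,9-trimethyl-1,4-dioxaspiro[4.5]dec-7-ene
Conditions: MeCOC(N2)PO(OMe)2, K2CO3, MeOH, 0 °C → rt
Reagents that add atoms: dimethyl (1-diazo-2-oxopropyl)phosphonate, CC(=O)C(=[N+]=[N-])P(=O)(OC)OC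
Why: Ohira–Bestmann (Seyferth–Gilbert) homologation of the aldehyde to the terminal alkyne under mild base, which should leave the trans-oxirane intact.

Step 7
Reactants: 9 8-[(2S,3S)-3-ethynyloxiran-2-yl]-7,9,9-trimethyl-1,4-dioxaspiro[4.5]dec-7-ene
Product: 10 (2R,7aR)-2-ethynyl-4,4,7a-trimethyl-4,5,7,7a-tetrahydro-2H-spiro[1-benzofuran-6,2'-[1,3]dioxolane]
Conditions: Cu(hfacac)2 (5 mol %; hfacac = CF3COCHCOCF3), toluene, 110 °C, sealed tube
Reagents that add atoms: none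
Why: Cu(hfacac)2 (divalent copper, a mild oxophilic Lewis acid) binds the oxirane oxygen and the C–O bond allylic to the tetrasubstituted ring alkene ionises, leaving a copper alkoxide on the ethynyl-bearing carbon (future C2) and an allyl cation over the future C3, C3a and C7a; the alkoxide then bonds to the tertiary terminus (O1–C7a) and the double bond ends at C3=C3a, a vinyl-oxirane to 2,5-dihydrofuran ring expansion by net 1,3-shift of oxygen. The closest known reaction type is this same Cu(hfacac)2-catalysed rearrangement of vinyl oxiranes, and it mirrors the epoxide-to-furanoid rearrangement of 5,6-epoxy carotenoid end groups. The dihydrofuran closes in a 5-endo mode by collapse of the alkoxide onto the allyl-cation terminus. C2 is not touched (its C–O bond survives), and the new quaternary centre C7a is set by C2: only the rotamer with C2 turned towards C7a can close, and in it the trans-oxirane geometry puts the C2 hydrogen next to the C7a methyl and the ethynyl group outside (allylic 1,3-strain), so suprafacial delivery of oxygen should give ethynyl and methyl trans, (2R,7aR). The spiro-ketal keeps the six-membered ring free of a competing stereocentre, so both ring faces are otherwise alike. The step needs cleavage of the allylic and not the propargylic C–O bond (secured by the electron-rich tetrasubstituted alkene) and ring closure ahead of 1,2-hydride shift or proton loss (secured by the tertiary cation terminus held within reach of the tethered alkoxide).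

Step 8
Reactants: 10 (2R,7aR)-2-ethynyl-4,4,7a-trimethyl-4,5,7,7a-tetrahydro-2H-spiro[1-benzofuran-6,2'-[1,3]dioxolane]
Product: 11 (2R,7aR)-2-ethynyl-4,4,7a-trimethyl-4,5,7,7a-tetrahydro-1-benzofuran-6(2H)-one
Conditions: PPTS (cat.), acetone–H2O (10:1), 50 °C
Reagents that add atoms: water, O
Why: mild acid-catalysed ketal hydrolysis unmasks the C6 ketone; C2 and C7a are not involved.

Step 9
Reactants: 11 (2R,7aR)-2-ethynyl-4,4,7a-trimethyl-4,5,7,7a-tetrahydro-1-benzofuran-6(2H)-one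
Product: 12 (2R,6S,7aR)-2-ethynyl-4,4,7a-trimethyl-2,4,5,6,7,7a-hexahydro-1-benzofuran-6-ol
Conditions: LiBH(s-Bu)3 (L-Selectride), THF, −78 °C; then H2O
Reagents that add atoms: none
Why: bulky-hydride ketone reduction; the syn-axial methyls on C4 and C7a block one face of the C6 carbonyl, so hydride should enter from the open equatorial side and give the axial (6S)-alcohol cis to the C7a methyl.

Step 10
Reactants: 12 (2R,6S,7aR)-2-ethynyl-4,4,7a-trimethyl-2,4,5,6,7,7a-hexahydro-1-benzofuran-6-ol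
Product: 14 (2R,6S,7aR)-2-(3-hydroxyprop-1-yn-1-yl)-4,4,7a-trimethyl-2,4,5,6,7,7a-hexahydro-1-benzofuran-6-ol, via dilithium alkoxide acetylide 13 (not isolated)
Conditions: n-BuLi (2.2 equiv), THF, −78 °C; (CH2O)n, −78 °C → rt
Reagents that add atoms: formaldehyde (as paraformaldehyde), C=O
Why: acetylide addition to formaldehyde (the alkoxide formed first is inert); no stereocentre is touched.

Step 11
Reactants: 14 (2R,6S,7aR)-2-(3-hydroxyprop-1-yn-1-yl)-4,4,7a-trimethyl-2,4,5,6,7,7a-hexahydro-1-benzofuran-6-ol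
Product: 16 (2R,6S,7aR)-2-[(1Z)-3-hydroxy-1-iodoprop-1-en-1-yl]-4,4,7a-trimethyl-2,4,5,6,7,7a-hexahydro-1-benzofuran-6-ol, via cyclic vinylalanate 15 (not isolated)
Conditions: NaAlH2(OCH2CH2OCH3)2 (Red-Al, 3.5 equiv), THF, 0 °C; EtOAc; then I2, −78 °C
Reagents that add atoms: iodine, [I][I]
Why: hydroxyl-directed trans-hydroalumination of the propargylic alcohol puts aluminium on the distal alkyne carbon in a five-membered alkoxyalanate, and iodinolysis with retention should give the (Z)-3-iodoallylic alcohol.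

Step 12
Reactants: 16 (2R,6S,7aR)-2-[(1Z)-3-hydroxy-1-iodoprop-1-en-1-yl]-4,4,7a-trimethyl-2,4,5,6,7,7a-hexahydro-1-benzofuran-6-ol
Product: 17 3-[(2R,6S,7aR)-6-hydroxy-4,4,7a-trimethyl-2,4,5,6,7,7a-hexahydro-1-benzofuran-2-yl]furan-2(5H)-one
Conditions: PdCl2(PPh3)2 (5 mol %), CO (1 atm), Et3N, THF, 50 °C
Reagents that add atoms: carbon monoxide, [C-]#[O+]
Why: palladium-catalysed carbonylative lactonisation: oxidative addition of the vinyl iodide to zerovalent palladium formed in the flask, CO insertion, and capture of the acyl–palladium by the cis hydroxymethyl group closes the butenolide.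

**Fragment 2 (steps 13–20)**

Step 13
Reactants: 18 (4R,6R)-4-hydroxy-2,2,6-trimethylcyclohexan-1-one
Product: 19 (4R,6R)-4-[(tert-butyldimethylsilyl)oxy]-2,2,6-trimethylcyclohexan-1-one
Conditions: t-BuMe2SiCl, imidazole, DMF, rt
Reagents that add atoms: tert-butyldimethylsilyl chloride, CC(C)(C)[Si](C)(C)Cl
Why: silyl protection of the secondary alcohol; the carbinol stereocentre comes from the chiral pool.

Step 14
Reactants: 19 (4R,6R)-4-[(tert-butyldimethylsilyl)oxy]-2,2,6-trimethylcyclohexan-1-one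
Product: 21 (4R)-4-[(tert-butyldimethylsilyl)oxy]-2,6,6-trimethylcyclohex-1-en-1-yl trifluoromethanesulfonate, via lithium enolate 20 (not isolated)
Conditions: LiN(i-Pr)2, THF, −78 → 0 °C; PhNTf2, −78 °C → rt
Reagents that add atoms: N-phenylbis(trifluoromethanesulfonimide), O=S(=O)(N(c1ccccc1)S(=O)(=O)C(F)(F)F)C(F)(F)F
Why: enol triflate formation from the only possible enolate; the C6 stereocentre is erased and C4 is untouched.

Step 15
Reactants: 21 (4R)-4-[(tert-butyldimethylsilyl)oxy]-2,6,6-trimethylcyclohex-1-en-1-yl trifluoromethanesulfonate; 22 (2E)-3-methylpent-2-en-4-yn-1-ol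
Product: 23 (2E)-5-{(4R)-4-[(tert-butyldimethylsilyl)oxy]-2,6,6-trimethylcyclohex-1-en-1-yl}-3-methylpent-2-en-4-yn-1-ol
Conditions: Pd(PPh3)4 (5 mol %), CuI (10 mol %), Et3N, DMF, rt
Reagents that add atoms: none
Why: Sonogashira coupling of the vinyl triflate with the terminal alkyne; the (E)-alkene of 22 is untouched.

Step 16
Reactants: 23 (2E)-5-{(4R)-4-[(tert-butyldimethylsilyl)oxy]-2,6,6-trimethylcyclohex-1-en-1-yl}-3-methylpent-2-en-4-yn-1-ol
Product: 24 (2E)-5-{(4R)-4-[(tert-butyldimethylsilyl)oxy]-2,6,6-trimethylcyclohex-1-en-1-yl}-3-methylpent-2-en-4-ynal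
Conditions: MnO2, CH2Cl2, rt, dark
Reagents that add atoms: none
Why: MnO2 oxidation of the allylic alcohol to the enal.

Step 17
Reactants: 24 (2E)-5-{(4R)-4-[(tert-butyldimethylsilyl)oxy]-2,6,6-trimethylcyclohex-1-en-1-yl}-3-methylpent-2-en-4-ynal; 25 ethyl (2E)-4-(diethoxyphosphoryl)but-2-enoate
Product: 27 ethyl (2E,4E,6E)-9-{(4R)-4-[(tert-butyldimethylsilyl)oxy]-2,6,6-trimethylcyclohex-1-en-1-yl}-7-methylnona-2,4,6-trien-8-ynoate, via lithiated phosphonate 26 (not isolated)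
Conditions: LiN(SiMe3)2, THF, −78 °C; then 24, −78 → 0 °C, dark
Reagents that add atoms: none
Why: Horner–Wadsworth–Emmons olefination with the stabilised vinylogous phosphonate anion should give the new (E)-double bond, and the (E)-double bond of the reagent is kept.

Step 18
Reactants: 27 ethyl (2E,4E,6E)-9-{(4R)-4-[(tert-butyldimethylsilyl)oxy]-2,6,6-trimethylcyclohex-1-en-1-yl}-7-methylnona-2,4,6-trien-8-ynoate
Product: 28 (2E,4E,6E)-9-{(4R)-4-[(tert-butyldimethylsilyl)oxy]-2,6,6-trimethylcyclohex-1-en-1-yl}-7-methylnona-2,4,6-trien-8-yn-1-ol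
Conditions: i-Bu2AlH (DIBAL-H, 2.2 equiv), CH2Cl2, −78 °C
Reagents that add atoms: none
Why: 1,2-reduction of the conjugated ester to the allylic alcohol by the aluminium hydride.

Step 19
Reactants: 28 (2E,4E,6E)-9-{(4R)-4-[(tert-butyldimethylsilyl)oxy]-2,6,6-trimethylcyclohex-1-en-1-yl}-7-methylnona-2,4,6-trien-8-yn-1-ol
Product: 29 (2E,4E,6E)-9-{(4R)-4-[(tert-butyldimethylsilyl)oxy]-2,6,6-trimethylcyclohex-1-en-1-yl}-7-methylnona-2,4,6-trien-8-ynal
Conditions: MnO2, CH2Cl2, rt, dark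
Reagents that add atoms: none
Why: MnO2 oxidation of the allylic alcohol to the trienynal.

Step 20
Reactants: 29 (2E,4E,6E)-9-{(4R)-4-[(tert-butyldimethylsilyl)oxy]-2,6,6-trimethylcyclohex-1-en-1-yl}-7-methylnona-2,4,6-trien-8-ynal; 30 2-(triphenyl-λ5-phosphanylidene)propanal
Product: 31 (2E,4E,6E,8E)-11-{(4R)-4-[(tert-butyldimethylsilyl)oxy]-2,6,6-trimethylcyclohex-1-en-1-yl}-2,9-dimethylundeca-2,4,6,8-tetraen-10-ynal
Conditions: toluene, 90 °C, dark
Reagents that add atoms: none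
Why: Wittig olefination with the stabilised formyl ylide should give the (E)-trisubstituted enal, which is too hindered to react a second time.

**Union and end game (steps 21–22)**

Step 21
Reactants: 17 3-[(2R,6S,7aR)-6-hydroxy-4,4,7a-trimethyl-2,4,5,6,7,7a-hexahydro-1-benzofuran-2-yl]furan-2(5H)-one; 31 (2E,4E,6E,8E)-11-{(4R)-4-[(tert-butyldimethylsilyl)oxy]-2,6,6-trimethylcyclohex-1-en-1-yl}-2,9-dimethylundeca-2,4,6,8-tetraen-10-ynal
Product: 34 (5Z)-3-[(2R,6S,7aR)-6-[(tert-butyldimethylsilyl)oxy]-4,4,7a-trimethyl-2,4,5,6,7,7a-hexahydro-1-benzofuran-2-yl]-5-[(2E,4E,6E,8E)-11-{(4R)-4-[(tert-butyldimethylsilyl)oxy]-2,6,6-trimethylcyclohex-1-en-1-yl}-2,9-dimethylundeca-2,4,6,8-tetraen-10-yn-1-ylidene]furan-2(5H)-one, via silyloxyfuran 32 (not isolated), via aldol silyl ether 33 (not isolated)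
Conditions: t-BuMe2SiOTf (3.5 equiv), i-Pr2NEt (5 equiv), CH2Cl2, −78 → 0 °C; then DBU (3 equiv), rt, dark
Reagents that add atoms: tert-butyldimethylsilyl trifluoromethanesulfonate, CC(C)(C)[Si](C)(C)OS(=O)(=O)C(F)(F)F
Why: one-flask vinylogous Mukaiyama aldol addition of the 2-silyloxyfuran (through C5) to the aldehyde, then DBU-induced E1cB loss of silanol; the (Z)-ylidene (chain syn to the ring oxygen) should be favoured because the (E)-isomer suffers allylic strain with H4, the two transient carbinol centres are destroyed, and the C6 hydroxyl is silylated in the same flask.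

Step 22
Reactants: 34 (5Z)-3-[(2R,6S,7aR)-6-[(tert-butyldimethylsilyl)oxy]-4,4,7a-trimethyl-2,4,5,6,7,7a-hexahydro-1-benzofuran-2-yl]-5-[(2E,4E,6E,8E)-11-{(4R)-4-[(tert-butyldimethylsilyl)oxy]-2,6,6-trimethylcyclohex-1-en-1-yl}-2,9-dimethylundeca-2,4,6,8-tetraen-10-yn-1-ylidene]furan-2(5H)-one
Product: 35 (5Z)-3-[(2R,6S,7aR)-6-hydroxy-4,4,7a-trimethyl-2,4,5,6,7,7a-hexahydro-1-benzofuran-2-yl]-5-[(2E,4E,6E,8E)-11-[(4R)-4-hydroxy-2,6,6-trimethylcyclohex-1-en-1-yl]-2,9-dimethylundeca-2,4,6,8-tetraen-10-yn-1-ylidene]furan-2(5H)-one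
Conditions: Bu4NF, AcOH (1:1), THF, 0 °C → rt, dark
Reagents that add atoms: none
Why: fluoride-mediated cleavage of both silyl ethers, buffered with acetic acid to spare the ylidenebutenolide, the allylic ether and the polyene; no stereocentre is touched.

## Compound list

1 | rac-2,2,6-trimethylcyclohexane-1,4-dione | CC1CC(=O)CC(C)(C)C1=O | starting material
2 | rac-7,7,9-trimethyl-1,4-dioxaspiro[4.5]decan-8-one | CC1CC2(CC(C)(C)C1=O)OCCO2 | intermediate
3 | lithium 7,9,9-trimethyl-1,4-dioxaspiro[4.5]dec-7-en-8-olate | [Li+].CC1=C([O-])C(C)(C)CC2(C1)OCCO2 | intermediate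
4 | 7,9,9-trimethyl-1,4-dioxaspiro[4.5]dec-7-en-8-yl trifluoromethanesulfonate | CC1=C(OS(=O)(=O)C(F)(F)F)C(C)(C)CC2(C1)OCCO2 | intermediate
5 | (E)-3-(tributylstannyl)prop-2-en-1-ol | CCCC[Sn](CCCC)(CCCC)/C=C/CO | starting material
6 | (E)-3-(7,9,9-trimethyl-1,4-dioxaspiro[4.5]dec-7-en-8-yl)prop-2-en-1-ol | CC1=C(/C=C/CO)C(C)(C)CC2(C1)OCCO2 | intermediate
7 | [(2S,3S)-3-(7,9,9-trimethyl-1,4-dioxaspiro[4.5]dec-7-en-8-yl)oxiran-2-yl]methanol | CC1=C([C@@H]2O[C@H]2CO)C(C)(C)CC3(C1)OCCO3 | intermediate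
8 | (2R,3S)-3-(7,9,9-trimethyl-1,4-dioxaspiro[4.5]dec-7-en-8-yl)oxirane-2-carbaldehyde | CC1=C([C@@H]2O[C@H]2C=O)C(C)(C)CC3(C1)OCCO3 | intermediate
9 | 8-[(2S,3S)-3-ethynyloxiran-2-yl]-7,9,9-trimethyl-1,4-dioxaspiro[4.5]dec-7-ene | CC1=C([C@@H]2O[C@H]2C#C)C(C)(C)CC3(C1)OCCO3 | intermediate
10 | (2R,7aR)-2-ethynyl-4,4,7a-trimethyl-4,5,7,7a-tetrahydro-2H-spiro[1-benzofuran-6,2'-[1,3]dioxolane] | C#C[C@H]1C=C2C(C)(C)CC3(OCCO3)C[C@@]2(C)O1 | intermediate
11 | (2R,7aR)-2-ethynyl-4,4,7a-trimethyl-4,5,7,7a-tetrahydro-1-benzofuran-6(2H)-one | C#C[C@H]1C=C2C(C)(C)CC(=O)C[C@@]2(C)O1 | intermediate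
12 | (2R,6S,7aR)-2-ethynyl-4,4,7a-trimethyl-2,4,5,6,7,7a-hexahydro-1-benzofuran-6-ol | C#C[C@H]1C=C2C(C)(C)C[C@H](O)C[C@@]2(C)O1 | intermediate
13 | dilithium salt of 12 (C6 alkoxide and acetylide) | [Li+].[Li+].[C-]#C[C@H]1C=C2C(C)(C)C[C@H]([O-])C[C@@]2(C)O1 | intermediate
14 | (2R,6S,7aR)-2-(3-hydroxyprop-1-yn-1-yl)-4,4,7a-trimethyl-2,4,5,6,7,7a-hexahydro-1-benzofuran-6-ol | OCC#C[C@H]1C=C2C(C)(C)C[C@H](O)C[C@@]2(C)O1 | intermediate
15 | disodium cyclic vinylalanate of 14 (2,2-bis(2-methoxyethoxy)-2,5-dihydro-1,2-oxaluminol-2-uide with aluminium on the alkene carbon that carries the benzofuranyl group; C6 alkoxide) | [Na+].[Na+].COCCO[Al-]1(OCCOC)OCC=C1[C@H]1C=C2C(C)(C)C[C@H]([O-])C[C@@]2(C)O1 | intermediate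
16 | (2R,6S,7aR)-2-[(1Z)-3-hydroxy-1-iodoprop-1-en-1-yl]-4,4,7a-trimethyl-2,4,5,6,7,7a-hexahydro-1-benzofuran-6-ol | OC/C=C(\I)[C@H]1C=C2C(C)(C)C[C@H](O)C[C@@]2(C)O1 | intermediate
17 | 3-[(2R,6S,7aR)-6-hydroxy-4,4,7a-trimethyl-2,4,5,6,7,7a-hexahydro-1-benzofuran-2-yl]furan-2(5H)-one | O=C1OCC=C1[C@H]1C=C2C(C)(C)C[C@H](O)C[C@@]2(C)O1 | intermediate
18 | (4R,6R)-4-hydroxy-2,2,6-trimethylcyclohexan-1-one (actinol) | CC1(C)C[C@H](O)C[C@@H](C)C1=O | starting material
19 | (4R,6R)-4-[(tert-butyldimethylsilyl)oxy]-2,2,6-trimethylcyclohexan-1-one | CC1(C)C[C@H](O[Si](C)(C)C(C)(C)C)C[C@@H](C)C1=O | intermediate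
20 | lithium (4R)-4-[(tert-butyldimethylsilyl)oxy]-2,6,6-trimethylcyclohex-1-en-1-olate | [Li+].CC1=C([O-])C(C)(C)C[C@H](O[Si](C)(C)C(C)(C)C)C1 | intermediate
21 | (4R)-4-[(tert-butyldimethylsilyl)oxy]-2,6,6-trimethylcyclohex-1-en-1-yl trifluoromethanesulfonate | CC1=C(OS(=O)(=O)C(F)(F)F)C(C)(C)C[C@H](O[Si](C)(C)C(C)(C)C)C1 | intermediate
22 | (2E)-3-methylpent-2-en-4-yn-1-ol | C#C/C(C)=C/CO | starting material
23 | (2E)-5-{(4R)-4-[(tert-butyldimethylsilyl)oxy]-2,6,6-trimethylcyclohex-1-en-1-yl}-3-methylpent-2-en-4-yn-1-ol | CC1=C(C#C/C(C)=C/CO)C(C)(C)C[C@H](O[Si](C)(C)C(C)(C)C)C1 | intermediate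
24 | (2E)-5-{(4R)-4-[(tert-butyldimethylsilyl)oxy]-2,6,6-trimethylcyclohex-1-en-1-yl}-3-methylpent-2-en-4-ynal | CC1=C(C#C/C(C)=C/C=O)C(C)(C)C[C@H](O[Si](C)(C)C(C)(C)C)C1 | intermediate
25 | ethyl (2E)-4-(diethoxyphosphoryl)but-2-enoate (triethyl 4-phosphonocrotonate) | CCOC(=O)/C=C/CP(=O)(OCC)OCC | starting material
26 | lithium salt of 25 (phosphonate-stabilised allyl anion) | [Li+].CCOC(=O)/C=C/[CH-]P(=O)(OCC)OCC | intermediate
27 | ethyl (2E,4E,6E)-9-{(4R)-4-[(tert-butyldimethylsilyl)oxy]-2,6,6-trimethylcyclohex-1-en-1-yl}-7-methylnona-2,4,6-trien-8-ynoate | CC1=C(C#C/C(C)=C/C=C/C=C/C(=O)OCC)C(C)(C)C[C@H](O[Si](C)(C)C(C)(C)C)C1 | intermediate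
28 | (2E,4E,6E)-9-{(4R)-4-[(tert-butyldimethylsilyl)oxy]-2,6,6-trimethylcyclohex-1-en-1-yl}-7-methylnona-2,4,6-trien-8-yn-1-ol | CC1=C(C#C/C(C)=C/C=C/C=C/CO)C(C)(C)C[C@H](O[Si](C)(C)C(C)(C)C)C1 | intermediate
29 | (2E,4E,6E)-9-{(4R)-4-[(tert-butyldimethylsilyl)oxy]-2,6,6-trimethylcyclohex-1-en-1-yl}-7-methylnona-2,4,6-trien-8-ynal | CC1=C(C#C/C(C)=C/C=C/C=C/C=O)C(C)(C)C[C@H](O[Si](C)(C)C(C)(C)C)C1 | intermediate
30 | 2-(triphenyl-λ5-phosphanylidene)propanal | CC(C=O)=P(c1ccccc1)(c1ccccc1)c1ccccc1 | starting material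
31 | (2E,4E,6E,8E)-11-{(4R)-4-[(tert-butyldimethylsilyl)oxy]-2,6,6-trimethylcyclohex-1-en-1-yl}-2,9-dimethylundeca-2,4,6,8-tetraen-10-ynal | CC1=C(C#C/C(C)=C/C=C/C=C/C=C(C)/C=O)C(C)(C)C[C@H](O[Si](C)(C)C(C)(C)C)C1 | intermediate
32 | tert-butyl{[(2R,6S,7aR)-2-{2-[(tert-butyldimethylsilyl)oxy]furan-3-yl}-4,4,7a-trimethyl-2,4,5,6,7,7a-hexahydro-1-benzofuran-6-yl]oxy}dimethylsilane | CC(C)(C)[Si](C)(C)Oc1occc1[C@H]1C=C2C(C)(C)C[C@H](O[Si](C)(C)C(C)(C)C)C[C@@]2(C)O1 | intermediate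
33 | 5-[(2E,4E,6E,8E)-1-[(tert-butyldimethylsilyl)oxy]-11-{(4R)-4-[(tert-butyldimethylsilyl)oxy]-2,6,6-trimethylcyclohex-1-en-1-yl}-2,9-dimethylundeca-2,4,6,8-tetraen-10-yn-1-yl]-3-[(2R,6S,7aR)-6-[(tert-butyldimethylsilyl)oxy]-4,4,7a-trimethyl-2,4,5,6,7,7a-hexahydro-1-benzofuran-2-yl]furan-2(5H)-one (mixture of epimers at the two new carbinol carbons) | CC1=C(C#C/C(C)=C/C=C/C=C/C=C(C)/C(O[Si](C)(C)C(C)(C)C)C2OC(=O)C([C@H]3C=C4C(C)(C)C[C@H](O[Si](C)(C)C(C)(C)C)C[C@@]4(C)O3)=C2)C(C)(C)C[C@H](O[Si](C)(C)C(C)(C)C)C1 | intermediate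
34 | (5Z)-3-[(2R,6S,7aR)-6-[(tert-butyldimethylsilyl)oxy]-4,4,7a-trimethyl-2,4,5,6,7,7a-hexahydro-1-benzofuran-2-yl]-5-[(2E,4E,6E,8E)-11-{(4R)-4-[(tert-butyldimethylsilyl)oxy]-2,6,6-trimethylcyclohex-1-en-1-yl}-2,9-dimethylundeca-2,4,6,8-tetraen-10-yn-1-ylidene]furan-2(5H)-one | CC1=C(C#C/C(C)=C/C=C/C=C/C=C(C)/C=C2/C=C([C@H]3C=C4C(C)(C)C[C@H](O[Si](C)(C)C(C)(C)C)C[C@@]4(C)O3)C(=O)O2)C(C)(C)C[C@H](O[Si](C)(C)C(C)(C)C)C1 | intermediate
35 | (5Z)-3-[(2R,6S,7aR)-6-hydroxy-4,4,7a-trimethyl-2,4,5,6,7,7a-hexahydro-1-benzofuran-2-yl]-5-[(2E,4E,6E,8E)-11-[(4R)-4-hydroxy-2,6,6-trimethylcyclohex-1-en-1-yl]-2,9-dimethylundeca-2,4,6,8-tetraen-10-yn-1-ylidene]furan-2(5H)-one | CC1=C(C#C/C(C)=C/C=C/C=C/C=C(C)/C=C2/C=C([C@H]3C=C4C(C)(C)C[C@H](O)C[C@@]4(C)O3)C(=O)O2)C(C)(C)C[C@H](O)C1 | target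

## Step count and risks

Total step count: 22. Longest linear sequence: 14 steps (steps 1 to 12, then 21 and 22).

**Step 7.** The risk is poor facial selectivity at C7a, because the slim ethynyl group may exert too little allylic strain to hold the C2 hydrogen next to the C7a methyl, together with diversion of the opened oxirane into 1,2-hydride shift. The fallback changes what is rearranged and when the alkyne appears. It sets out from 8: dibromo-olefination (CBr4, PPh3, Et3N, CH2Cl2, 0 °C) should give 8-[(2S,3S)-3-(2,2-dibromoethenyl)oxiran-2-yl]-7,9,9-trimethyl-1,4-dioxaspiro[4.5]dec-7-ene F1. Its much bulkier sp2 substituent is then carried through the same copper-catalysed ring expansion to (2R,7aR)-2-(2,2-dibromoethenyl)-4,4,7a-trimethyl-4,5,7,7a-tetrahydro-2H-spiro[1-benzofuran-6,2'-[1,3]dioxolane] F2. Treatment with n-BuLi (2.2 equiv, THF, −78 °C; Fritsch–Buttenberg–Wiechell rearrangement) and NH4Cl quench unveils the alkyne, and the route is rejoined at 10.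

**Step 21.** The risks are ionisation of the allylic C7a–O1 ether by the silyl triflate, vinylogous β-elimination of O1 from the furanolate under DBU, decay of the polyenal before it is consumed, and erosion of the (Z)-geometry. The fallback separates the stages and replaces the base-induced elimination by a neutral dehydration. It sets out from 17 and 31: 17 is converted with t-BuMe2SiOTf and Et3N (CH2Cl2, 0 °C) into silyloxyfuran 32, which is isolated. A short vinylogous Mukaiyama aldol addition to 31 (BF3·OEt2, CH2Cl2, −78 °C, aqueous work-up) should give 5-[(2E,4E,6E,8E)-11-{(4R)-4-[(tert-butyldimethylsilyl)oxy]-2,6,6-trimethylcyclohex-1-en-1-yl}-1-hydroxy-2,9-dimethylundeca-2,4,6,8-tetraen-10-yn-1-yl]-3-[(2R,6S,7aR)-6-[(tert-butyldimethylsilyl)oxy]-4,4,7a-trimethyl-2,4,5,6,7,7a-hexahydro-1-benzofuran-2-yl]furan-2(5H)-one F3. Anti-selective dehydration under Mitsunobu conditions (PPh3, diethyl azodicarboxylate, THF, 0 °C) then rejoins the route at 34.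

**Step 11.** The risks are β-elimination of the ring oxygen from the vinylalanate (allene formation) and over-reduction before iodinolysis. The fallback avoids a carbanionic vinyl metal. It sets out from 14: ruthenium-catalysed trans-hydrosilylation (Et3SiH, [Cp*Ru(MeCN)3]PF6 2 mol %, CH2Cl2, 0 °C), with silicon placed distal to the free hydroxymethyl group, should give (2R,6S,7aR)-2-[(1Z)-3-hydroxy-1-(triethylsilyl)prop-1-en-1-yl]-4,4,7a-trimethyl-2,4,5,6,7,7a-hexahydro-1-benzofuran-6-ol F4. Iododesilylation with retention (N-iodosuccinimide, 2,6-lutidine, (CF3)2CHOH, 0 °C) rejoins the route at 16.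

## Further compounds

F1 | step 7 | 8-[(2S,3S)-3-(2,2-dibromoethenyl)oxiran-2-yl]-7,9,9-trimethyl-1,4-dioxaspiro[4.5]dec-7-ene | CC1=C([C@@H]2O[C@H]2C=C(Br)Br)C(C)(C)CC3(C1)OCCO3
F2 | step 7 | (2R,7aR)-2-(2,2-dibromoethenyl)-4,4,7a-trimethyl-4,5,7,7a-tetrahydro-2H-spiro[1-benzofuran-6,2'-[1,3]dioxolane] | BrC(Br)=C[C@H]1C=C2C(C)(C)CC3(OCCO3)C[C@@]2(C)O1
F3 | step 21 | 5-[(2E,4E,6E,8E)-11-{(4R)-4-[(tert-butyldimethylsilyl)oxy]-2,6,6-trimethylcyclohex-1-en-1-yl}-1-hydroxy-2,9-dimethylundeca-2,4,6,8-tetraen-10-yn-1-yl]-3-[(2R,6S,7aR)-6-[(tert-butyldimethylsilyl)oxy]-4,4,7a-trimethyl-2,4,5,6,7,7a-hexahydro-1-benzofuran-2-yl]furan-2(5H)-one (mixture of epimers at the two carbinol carbons) | CC1=C(C#C/C(C)=C/C=C/C=C/C=C(C)/C(O)C2OC(=O)C([C@H]3C=C4C(C)(C)C[C@H](O[Si](C)(C)C(C)(C)C)C[C@@]4(C)O3)=C2)C(C)(C)C[C@H](O[Si](C)(C)C(C)(C)C)C1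
F4 | step 11 | (2R,6S,7aR)-2-[(1Z)-3-hydroxy-1-(triethylsilyl)prop-1-en-1-yl]-4,4,7a-trimethyl-2,4,5,6,7,7a-hexahydro-1-benzofuran-6-ol | OC/C=C(\[Si](CC)(CC)CC)[C@H]1C=C2C(C)(C)C[C@H](O)C[C@@]2(C)O1
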